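**Strategy**

The target is the 9-O-stearate of (7S,8R,8'R)-lariciresinol. The route rests on the fact that C8 of the tetrahydrofuran ring (O1, C7, C8, C8', C9') sits between the aryl-bearing C7 and C8'. The ring is therefore carried as an (S)-5-aryl butenolide with C9' as the lactone carbonyl. In one flask a copper-catalysed hydroxymethyl-anion equivalent adds to C8 anti to the C7 aryl (C8–C9), and the enolate is condensed with silylated vanillin (C8'–C7') to a benzylidene lactone. Hydrogenation anti to the C8 arm then sets C8' cis; lactone-to-ether reduction, Tamao oxidation and lipase acylation finish the synthesis.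

Key step: step 6

Remark: lignan numbering is used (C7 aryl-bearing ring carbon, C8 and C8' ring CH, C9' ring CH2, C9 exocyclic CH2O, C7' benzylic CH2); TBS = tert-butyldimethylsilyl; the given SMILES is read as (7S,8R,8'R), i.e. 7,8-trans and 8,8'-cis.

**Route**

Step 1
Reactants: 1 vanillin
Product: 2 4-(TBSO)-3-methoxybenzaldehyde
Conditions: TBSCl, imidazole, DMF, rt
Reagents that add atoms: tert-butyldimethylsilyl chloride, CC(C)(C)[Si](C)(C)Cl
Why: Imidazole-promoted silylation of a phenol; the aryl silyl ether should survive every step up to the final fluoride treatment and avoids a hydrogenolytic deprotection next to the benzylic C7–O bond.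

Step 2
Reactants: 2 4-(TBSO)-3-methoxybenzaldehyde; 3 methyl acrylate
Product: 4 methyl 4-[4-(TBSO)-3-methoxyphenyl]-4-oxobutanoate
Conditions: 3-benzyl-5-(2-hydroxyethyl)-4-methylthiazolium chloride (15 mol %), Et3N, DMF, 70 °C
Reagents that add atoms: none
Why: Stetter reaction, in which the thiazolylidene formed from the salt and Et3N turns the aldehyde carbon into an acyl-anion equivalent that adds 1,4 to the acrylate, run in an aprotic medium to spare the aryl silyl ether.

Step 3
Reactants: 4 methyl 4-[4-(TBSO)-3-methoxyphenyl]-4-oxobutanoate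
Product: 6 (5S)-5-[4-(TBSO)-3-methoxyphenyl]dihydrofuran-2(3H)-one, via (S)-hydroxy ester 5 (not isolated)
Conditions: RuCl(p-cymene)[(S,S)-TsDPEN] (1 mol %), HCO2H/Et3N 5:2, EtOAc, 40 °C; then PPTS (cat.), toluene, 60 °C
Reagents that add atoms: none
Why: Noyori–Ikariya asymmetric transfer hydrogenation of an aryl ketone, where the (S,S)-ligand controls hydride delivery to one ketone face and sets C7 as S (same sense as acetophenone to (S)-1-phenylethanol), followed by mild acid-catalysed lactonisation that leaves the C7–O bond intact.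

Step 4
Reactants: 6 (5S)-5-[4-(TBSO)-3-methoxyphenyl]dihydrofuran-2(3H)-one
Product: 10 (5S)-5-[4-(TBSO)-3-methoxyphenyl]furan-2(5H)-one, via lithium enolate 7 (not isolated), via α-phenylselanyl lactone 8 (not isolated), via selenoxide 9 (not isolated)
Conditions: LiN(i-Pr)2, THF, −78 °C; PhSeBr, −78 °C; then AcOH, 30% H2O2, 0 °C to rt
Reagents that add atoms: none
Why: α-Selenenylation of the lactone enolate followed by oxidation and selenoxide syn-elimination, which can only eliminate toward C8 and takes place in an acidic medium in which the acidic C7–H of the butenolide is not removed, so the C7 configuration should be kept.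

Step 5
Reactants: 11 (chloromethyl)(isopropoxy)dimethylsilane
Product: 12 [(isopropoxydimethylsilyl)methyl]magnesium chloride
Conditions: Mg turnings, BrCH2CH2Br (cat.), THF, 40 °C to reflux
Reagents that add atoms: magnesium, [Mg]
Why: Grignard formation by magnesium insertion into an α-silyl alkyl chloride, with the hindered isopropoxy group protecting silicon from attack by the reagent.

Step 6
Reactants: 10 (5S)-5-[4-(TBSO)-3-methoxyphenyl]furan-2(5H)-one; 12 [(isopropoxydimethylsilyl)methyl]magnesium chloride; 2 4-(TBSO)-3-methoxybenzaldehyde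
Product: 16 (3E,4S,5S)-3-[4-(TBSO)-3-methoxybenzylidene]-5-[4-(TBSO)-3-methoxyphenyl]-4-{[isopropoxy(dimethyl)silyl]methyl}dihydrofuran-2(3H)-one, via chloromagnesium enolate 13 (not isolated), via chloromagnesium aldolate 14 (not isolated), via aldol acetate 15 (not isolated)
Conditions: CuBr·SMe2 (10 mol %), THF, −78 °C, 12 added slowly; then 2, −78 °C; then Ac2O, −78 to 0 °C; then DBU, 0 °C to rt
Reagents that add atoms: none
Why: Transmetalation of 12 to the monovalent copper catalyst gives an organocuprate that adds to C8 of 10 through a copper–alkene π-complex and reductive elimination, forming C8–C9 and enolate 13; 13 adds to aldehyde 2 (C8'–C7', aldolate 14), Ac2O converts 14 into acetate 15, and DBU causes E1cB loss of acetate to the conjugated E-benzylidene 16. The closest known reaction type is the copper-catalysed conjugate addition of Grignard reagents to γ-substituted butenolides with aldehyde trapping of the enolate, here with the Tamao silylmethyl Grignard as hydroxymethyl-anion equivalent. No ring is closed, because the lactone already is the future tetrahydrofuran ring with C9' at the carbonyl oxidation level. The one new stereocentre, C8, is controlled by the C7 aryl group, which shields one face of the flat butenolide so that the cuprate enters anti and C9 ends up trans to the aryl; the configurations at C8' and C7' in 14 and 15 are erased by the elimination. The step needs 1,4-addition to win over 1,2-addition and over removal of the benzylic, allylic C7–H (which would racemise C7 through the 2-oxidofuran); this is secured by the soft, weakly basic α-silyl organocopper, slow addition of 12 at −78 °C, and the electron-donating para-silyloxy group on the C7 aryl, which lowers the acidity of C7–H. The alkene geometry is not critical, since either isomer would be reduced to the same C8' centre in step 7.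

Step 7
Reactants: 16 (3E,4S,5S)-benzylidene lactone
Product: 17 (3R,4S,5S)-3-[4-(TBSO)-3-methoxybenzyl]-5-[4-(TBSO)-3-methoxyphenyl]-4-{[isopropoxy(dimethyl)silyl]methyl}dihydrofuran-2(3H)-one
Conditions: H2 (10 bar), RhCl(PPh3)3 (5 mol %), toluene/i-PrOH, 40 °C
Reagents that add atoms: none
Why: Homogeneous hydrogenation under steric approach control should deliver H2 to the exocyclic alkene from the face opposite the adjacent C8 silylmethyl arm (held pseudo-axial by allylic 1,3-strain with the E-aryl group), placing the C8' benzyl cis to C9, and unlike palladium on carbon this catalyst does not hydrogenolyse the benzylic C7–O bond.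

Step 8
Reactants: 17 (3R,4S,5S)-cis lactone
Product: 18 (3R,4S,5S)-3-[4-(TBSO)-3-methoxybenzyl]-5-[4-(TBSO)-3-methoxyphenyl]-4-{[isopropoxy(dimethyl)silyl]methyl}tetrahydrofuran-2-ol (anomer mixture)
Conditions: i-Bu2AlH, CH2Cl2, −78 °C; aq. potassium sodium tartrate
Reagents that add atoms: none
Why: Partial reduction of a γ-lactone, which stops at the tetrahedral aluminium hemiacetal at −78 °C and gives the lactol on neutral work-up without base that could epimerise C8'.

Step 9
Reactants: 18 lactol
Product: 20 (2S,3S,4R)-4-[4-(TBSO)-3-methoxybenzyl]-2-[4-(TBSO)-3-methoxyphenyl]-3-{[isopropoxy(dimethyl)silyl]methyl}tetrahydrofuran, via oxocarbenium ion 19 (not isolated)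
Conditions: Et3SiH, BF3·OEt2, CH2Cl2, −78 °C; Et3N quench
Reagents that add atoms: none
Why: Ionic hydrogenation of a lactol, in which BF3 ionises the hemiacetal to oxocarbenium ion 19 and Et3SiH reduces it at C9', a carbon that carries no stereocentre, while at −78 °C the benzylic C7–O bond should stay un-ionised.

Step 10
Reactants: 20 (2S,3S,4R)-tetrahydrofuran silane
Product: 21 (+)-lariciresinol, [(2S,3R,4R)-4-(4-hydroxy-3-methoxybenzyl)-2-(4-hydroxy-3-methoxyphenyl)tetrahydrofuran-3-yl]methanol
Conditions: KF, KHCO3, 30% H2O2, THF/MeOH 1:1, rt; then aq. Na2S2O3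
Reagents that add atoms: hydrogen peroxide, OO
Why: Tamao–Fleming oxidation, in which hydroperoxide adds to the fluoride-activated alkoxysilane (or to a fluorosilane, should step 9 have exchanged isopropoxide for fluoride) and C9 migrates from silicon to oxygen, while fluoride and bicarbonate in methanol cleave both aryl silyl ethers in the same flask; with the lactone carbonyl already removed, the new C9 hydroxyl cannot translactonise.

Step 11
Reactants: 21 (+)-lariciresinol; 22 vinyl stearate
Product: 23 [(2S,3R,4R)-4-(4-hydroxy-3-methoxybenzyl)-2-(4-hydroxy-3-methoxyphenyl)tetrahydrofuran-3-yl]methyl octadecanoate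
Conditions: Novozym 435 (immobilised Candida antarctica lipase B), t-BuOMe/THF, 4 Å molecular sieves, 45 °C
Reagents that add atoms: none
Why: Lipase-catalysed irreversible transesterification with a vinyl ester, in which the enzyme acylates primary aliphatic alcohols but not phenols, so only the C9 hydroxyl should be stearoylated.

**Compound list**

1 | vanillin | COc1cc(C=O)ccc1O | starting material
2 | 4-(TBSO)-3-methoxybenzaldehyde | COc1cc(C=O)ccc1O[Si](C)(C)C(C)(C)C | intermediate
3 | methyl acrylate | C=CC(=O)OC | starting material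
4 | methyl 4-[4-(TBSO)-3-methoxyphenyl]-4-oxobutanoate | COC(=O)CCC(=O)c1ccc(O[Si](C)(C)C(C)(C)C)c(OC)c1 | intermediate
5 | methyl (4S)-4-hydroxy-4-[4-(TBSO)-3-methoxyphenyl]butanoate | COC(=O)CC[C@H](O)c1ccc(O[Si](C)(C)C(C)(C)C)c(OC)c1 | intermediate
6 | (5S)-5-[4-(TBSO)-3-methoxyphenyl]dihydrofuran-2(3H)-one | O=C1O[C@H](c2ccc(O[Si](C)(C)C(C)(C)C)c(OC)c2)CC1 | intermediate
7 | lithium enolate of 6 | [Li]OC1=CC[C@@H](c2ccc(O[Si](C)(C)C(C)(C)C)c(OC)c2)O1 | intermediate
8 | (5S)-5-[4-(TBSO)-3-methoxyphenyl]-3-(phenylselanyl)dihydrofuran-2(3H)-one (C3 epimers) | O=C1O[C@H](c2ccc(O[Si](C)(C)C(C)(C)C)c(OC)c2)CC1[Se]c1ccccc1 | intermediate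
9 | selenoxide of 8 | O=C1O[C@H](c2ccc(O[Si](C)(C)C(C)(C)C)c(OC)c2)CC1[Se](=O)c1ccccc1 | intermediate
10 | (5S)-5-[4-(TBSO)-3-methoxyphenyl]furan-2(5H)-one | O=C1O[C@H](c2ccc(O[Si](C)(C)C(C)(C)C)c(OC)c2)C=C1 | intermediate
11 | (chloromethyl)(isopropoxy)dimethylsilane | CC(C)O[Si](C)(C)CCl | starting material
12 | [(isopropoxydimethylsilyl)methyl]magnesium chloride | CC(C)O[Si](C)(C)C[Mg]Cl | intermediate
13 | chloromagnesium enolate of the (4S,5S)-4-(silylmethyl)-5-aryl lactone (C8–C9 formed, 7,8-trans) | Cl[Mg]OC1=C[C@H](C[Si](C)(C)OC(C)C)[C@@H](c2ccc(O[Si](C)(C)C(C)(C)C)c(OC)c2)O1 | intermediate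
14 | chloromagnesium aldolate (C8' and C7' epimers) | O=C1O[C@H](c2ccc(O[Si](C)(C)C(C)(C)C)c(OC)c2)[C@@H](C[Si](C)(C)OC(C)C)C1C(O[Mg]Cl)c1ccc(O[Si](C)(C)C(C)(C)C)c(OC)c1 | intermediate
15 | aldol acetate (C8' and C7' epimers) | O=C1O[C@H](c2ccc(O[Si](C)(C)C(C)(C)C)c(OC)c2)[C@@H](C[Si](C)(C)OC(C)C)C1C(OC(C)=O)c1ccc(O[Si](C)(C)C(C)(C)C)c(OC)c1 | intermediate
16 | (3E,4S,5S)-3-[4-(TBSO)-3-methoxybenzylidene]-5-[4-(TBSO)-3-methoxyphenyl]-4-{[isopropoxy(dimethyl)silyl]methyl}dihydrofuran-2(3H)-one | O=C1O[C@H](c2ccc(O[Si](C)(C)C(C)(C)C)c(OC)c2)[C@@H](C[Si](C)(C)OC(C)C)/C1=C\c1ccc(O[Si](C)(C)C(C)(C)C)c(OC)c1 | intermediate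
17 | (3R,4S,5S)-3-[4-(TBSO)-3-methoxybenzyl]-5-[4-(TBSO)-3-methoxyphenyl]-4-{[isopropoxy(dimethyl)silyl]methyl}dihydrofuran-2(3H)-one (4,5-trans, 3,4-cis) | O=C1O[C@H](c2ccc(O[Si](C)(C)C(C)(C)C)c(OC)c2)[C@@H](C[Si](C)(C)OC(C)C)[C@H]1Cc1ccc(O[Si](C)(C)C(C)(C)C)c(OC)c1 | intermediate
18 | lactol of 17 (anomer mixture) | OC1O[C@H](c2ccc(O[Si](C)(C)C(C)(C)C)c(OC)c2)[C@@H](C[Si](C)(C)OC(C)C)[C@H]1Cc1ccc(O[Si](C)(C)C(C)(C)C)c(OC)c1 | intermediate
19 | cyclic oxocarbenium hydroxytrifluoroborate from 18 | C1=[O+][C@H](c2ccc(O[Si](C)(C)C(C)(C)C)c(OC)c2)[C@@H](C[Si](C)(C)OC(C)C)[C@H]1Cc1ccc(O[Si](C)(C)C(C)(C)C)c(OC)c1.O[B-](F)(F)F | intermediate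
20 | (2S,3S,4R)-4-[4-(TBSO)-3-methoxybenzyl]-2-[4-(TBSO)-3-methoxyphenyl]-3-{[isopropoxy(dimethyl)silyl]methyl}tetrahydrofuran | C1O[C@H](c2ccc(O[Si](C)(C)C(C)(C)C)c(OC)c2)[C@@H](C[Si](C)(C)OC(C)C)[C@H]1Cc1ccc(O[Si](C)(C)C(C)(C)C)c(OC)c1 | intermediate
21 | (+)-lariciresinol, (7S,8R,8'R) | OC[C@H]1[C@@H](Cc2ccc(O)c(OC)c2)CO[C@@H]1c1ccc(O)c(OC)c1 | intermediate
22 | vinyl stearate | CCCCCCCCCCCCCCCCCC(=O)OC=C | starting material
23 | (7S,8R,8'R)-lariciresinol 9-O-stearate (CNP0168412.1) | CCCCCCCCCCCCCCCCCC(=O)OC[C@H]1[C@@H](Cc2ccc(O)c(OC)c2)CO[C@@H]1c1ccc(O)c(OC)c1 | target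

**Step count and risks**

Total step count: 11.
Longest linear sequence: 10 steps (steps 1–4 and 6–11 from vanillin); step 5 is a one-step branch.

Steps most likely to fail:

1. Step 6. The organometallic may remove the benzylic C7–H instead of adding 1,4 (racemisation and loss of the butenolide), or the enolate may be trapped incompletely and revert before acetylation. Fallback: the two C–C bonds are made in separate operations from 10. Reagent 12 with CuBr·SMe2 (cat.) and Me3SiCl in THF at −78 °C should give the silyl ketene acetal F1 by chlorosilane-accelerated conjugate addition, which outruns deprotonation. Aqueous work-up hydrolyses it to the trans-lactone F2. Deprotonation with LiN(i-Pr)2 at −78 °C and addition of 2 gives the aldol F3. Ac2O/DMAP converts F3 into acetate 15, where the fallback rejoins the route, and DBU then gives 16.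

2. Step 7. Facial selectivity may be poor, since the C7 aryl on the opposite face competes with the C8 arm, or the trisubstituted conjugated alkene may be reduced too slowly. Fallback: 16 is reduced by conjugate hydride delivery (NaBH4, NiCl2·6H2O, THF/i-PrOH, 0 °C) to the saturated lactone, expected mainly as the 8,8'-trans epimer F4. Deprotonation with LiN(SiMe3)2 in THF at −78 °C gives the lithium enolate F5, and kinetic protonation with 2,6-di-tert-butylphenol from the face opposite the C8 arm returns the cis-lactone 17. The same two operations would also correct wrong-epimer material from the hydrogenation.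

3. Step 9. The Lewis acid may ionise the benzylic C7–O bond (ring opening, C7 epimerisation, or silicon-assisted 1,3-elimination), or C8' may epimerise through the ring-opened hydroxy aldehyde. Fallback: lactol 18 is reduced with NaBH4 in THF/i-PrOH to the 7,9'-diol F6. The primary C9' hydroxyl is tosylated selectively (TsCl, Et3N, DMAP cat., CH2Cl2, 0 °C) to the monotosylate F7. NaH in THF then closes the ring by Williamson displacement at C9' by the C7 alkoxide, which leaves the C7–O bond intact and comes back at 20.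

**Further compounds**

F1 | step 6 | trimethylsilyl ketene acetal of the (4S,5S)-4-(silylmethyl)-5-aryl lactone | C[Si](C)(C)OC1=C[C@H](C[Si](C)(C)OC(C)C)[C@@H](c2ccc(O[Si](C)(C)C(C)(C)C)c(OC)c2)O1
F2 | step 6 | (4S,5S)-5-[4-(TBSO)-3-methoxyphenyl]-4-{[isopropoxy(dimethyl)silyl]methyl}dihydrofuran-2(3H)-one | O=C1O[C@H](c2ccc(O[Si](C)(C)C(C)(C)C)c(OC)c2)[C@@H](C[Si](C)(C)OC(C)C)C1
F3 | step 6 | aldol of F2 with 2 (C8' and C7' epimers) | O=C1O[C@H](c2ccc(O[Si](C)(C)C(C)(C)C)c(OC)c2)[C@@H](C[Si](C)(C)OC(C)C)C1C(O)c1ccc(O[Si](C)(C)C(C)(C)C)c(OC)c1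
F4 | step 7 | (3S,4S,5S)-epimer of 17 (8,8'-trans) | O=C1O[C@H](c2ccc(O[Si](C)(C)C(C)(C)C)c(OC)c2)[C@@H](C[Si](C)(C)OC(C)C)[C@@H]1Cc1ccc(O[Si](C)(C)C(C)(C)C)c(OC)c1
F5 | step 7 | lithium enolate of F4 | [Li]OC1=C(Cc2ccc(O[Si](C)(C)C(C)(C)C)c(OC)c2)[C@H](C[Si](C)(C)OC(C)C)[C@@H](c2ccc(O[Si](C)(C)C(C)(C)C)c(OC)c2)O1
F6 | step 9 | (1S,2S,3R)-3-[4-(TBSO)-3-methoxybenzyl]-1-[4-(TBSO)-3-methoxyphenyl]-2-{[isopropoxy(dimethyl)silyl]methyl}butane-1,4-diol | O[C@H](c1ccc(O[Si](C)(C)C(C)(C)C)c(OC)c1)[C@@H](C[Si](C)(C)OC(C)C)[C@H](CO)Cc1ccc(O[Si](C)(C)C(C)(C)C)c(OC)c1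
F7 | step 9 | primary (C9') p-toluenesulfonate of F6 | O[C@H](c1ccc(O[Si](C)(C)C(C)(C)C)c(OC)c1)[C@@H](C[Si](C)(C)OC(C)C)[C@H](COS(=O)(=O)c1ccc(C)cc1)Cc1ccc(O[Si](C)(C)C(C)(C)C)c(OC)c1
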